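The cedar run at its last reading, 10.0 h, holds 48.7% of its charge as D and 15.9% as E, so the fraction still in neither product is 35.4%, and the end ratio turns on how that fraction divides.

- cedar: L 1.1 M; X 110 mM; run made earlier
- flask: L 0.72 M; X 110 mM; time 4.0 d

cedar run (percent of the L charged)

| time / h | D / % | E / % |
|---|---|---|
| 0.667 | 6.0 | 2.5 |
| 2.00 | 14.1 | 6.1 |
| 3.00 | 20.2 | 8.0 |
| 5.00 | 31.1 | 11.9 |
| 8.00 | 41.6 | 14.2 |
| 10.0 | 48.7 | 15.9 |

(scatter of a reading: 0.5 percentage points)

- ratio of D to E at 8.0 min
- ratio of D to E at 4.0 d

- the numbers in the tables scatter by 0.5 percentage points (one standard deviation)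

Turned round, a ratio of 10 at the end needs E at 9.09% of the charge at most, even with D and E sharing the whole of it. That is less than cedar's last E, so E, which rose at every cedar reading, would have to turn and fall for that ratio to be reached. The reckoning here instead reads the late split, the selectivity factor of the last stretch: from 5.00 h to 10.0 h, cedar gained 4.40 parts of D per part of E, a reading that carries the scatter of 0.5 percentage points in each number. Dividing the open fraction at that split gives 3.45, the projected end ratio, on the assumption that fractions of the charge carry from cedar to the flask. The time 8.0 min comes before cedar's first reading, so this reckoning offers no early figure. The forecast gives 2.4 at 8.0 min and 12 at 4.0 d, the second in its words “I guess about 12, with very wide uncertainty”, higher than the projection.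

The flask gives 0.836 at 8.0 min and 3.67 at 4.0 d. Its E stands at 19.1% at 4.00 d, above the 9.09% that a ratio of 10 allows. The projection 3.45 lies below the flask's ratio at 4.0 d, by 0.220.

    L ⇌ Q (K = 1.56, k = 0.00264 s⁻¹)
    L + X → X + E (k = 2.24 × 10⁻⁴ L mol⁻¹ s⁻¹)
    X + Q → X + D (k = 3.43 × 10⁻⁴ L mol⁻¹ s⁻¹)
    E + X ⇌ Z + X, rate k4*[X]*[E] forward; the back reaction follows from the equilibrium constant (K = 0.572, k = 1.80 × 10⁻⁴ L mol⁻¹ s⁻¹)

For a neighbour flask charged with 2.9 M of L, the projected end ratio stays 3.45, since it is reckoned in fractions of the charge. That neighbour flask gives 3.67 at 4.0 d, with E at 19.1%.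

The readings were computed with constants of no real substance; noise was put on by code.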